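**Retrosynthetic overview**

1. The plan rests on the cyclohexa-2,4-diene ring (C1 quaternary and pyranone-bearing, C6 alkenyl-bearing). C2=C3 with the C3 methyl is read as a prop-1-ynyl group on C1, and C4=C5 with the C5 methyl as an isopropenyl group on C6. Cutting C3–C4 gives the open-chain 1,5-enyne 23.
2. The pyranone is built last on the C1 aldehyde 26 with the dianion of keto ester 27 (aldol, oxidation, lactonisation, O-methylation). The side-chain ketone stays a dioxolane until the final step.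
3. In enyne 23 the C1–C6 bond and both stereocentres come from a dianionic Ireland–Claisen rearrangement of the dienyl β-hydroxy ester 15. The carboxyl carbon becomes CH2OTBS and the CH(OH)Et arm becomes the propynyl group (oxidation, enol triflate, elimination).
4. Ester 15 comes from dienol 9 (ethyl pyruvate; ketal, Wittig, Horner–Wadsworth–Emmons, reduction) and hydroxy acid 14 (Evans aldol).
5. Ring order: cyclohexadiene first (step 15), 4-pyranone second (step 20).

Key step: step 15

Remark: ring atoms are numbered C1 (quaternary carbon that carries the pyranone) to C6 (CH that carries the alkenyl chain) throughout. C2 of acid 14 stops being a stereocentre on enolisation, so only its C3 configuration matters.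

**Route**

Step 1
Reactants: 1 ethyl pyruvate
Product: 2 ethyl 2-methyl-1,3-dioxolane-2-carboxylate
Conditions: ethylene glycol, TsOH·H2O (cat.), toluene, reflux, Dean–Stark
Reagents that add atoms: ethylene glycol, OCCO
Why: Acid-catalysed ketalisation of the ketone carbonyl with azeotropic removal of water leaves the ester untouched.

Step 2
Reactants: 2 ethyl 2-methyl-1,3-dioxolane-2-carboxylate
Product: 3 2-methyl-1,3-dioxolane-2-carbaldehyde
Conditions: i-Bu2AlH (1.05 equiv), CH2Cl2, −78 °C; aq potassium sodium tartrate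
Reagents that add atoms: none
Why: Partial ester reduction should stop at the aldehyde because the α,α-dioxygenated tetrahedral aluminate is stable at −78 °C until work-up.

Step 3
Reactants: 3 2-methyl-1,3-dioxolane-2-carbaldehyde; 4 2-(triphenylphosphoranylidene)propanal
Product: 5 (2E)-2-methyl-3-(2-methyl-1,3-dioxolan-2-yl)prop-2-enal
Conditions: toluene, 90 °C
Reagents that add atoms: none
Why: Wittig olefination of the non-enolisable aldehyde with the stabilised formyl ylide should give the E-trisubstituted enal (formyl group trans to the ketal carbon).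

Step 4
Reactants: 6 triethyl 2-phosphonopropionate; 5 (2E)-2-methyl-3-(2-methyl-1,3-dioxolan-2-yl)prop-2-enal
Product: 8 ethyl (2E,4E)-2,4-dimethyl-5-(2-methyl-1,3-dioxolan-2-yl)penta-2,4-dienoate, via sodium phosphonate carbanion 7 (not isolated)
Conditions: NaH, THF, 0 °C; then 5, 0 °C → rt
Reagents that add atoms: none
Why: Horner–Wadsworth–Emmons olefination of the enal by 1,2-addition of the α-methyl phosphonate anion should give the new trisubstituted alkene with E geometry.

Step 5
Reactants: 8 ethyl (2E,4E)-2,4-dimethyl-5-(2-methyl-1,3-dioxolan-2-yl)penta-2,4-dienoate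
Product: 9 (2E,4E)-2,4-dimethyl-5-(2-methyl-1,3-dioxolan-2-yl)penta-2,4-dien-1-ol
Conditions: i-Bu2AlH (2.2 equiv), CH2Cl2, −78 °C; aq potassium sodium tartrate
Reagents that add atoms: none
Why: 1,2-Reduction of the dienoate to the allylic alcohol leaves both alkene geometries and the ketal intact.

Step 6
Reactants: 10 (4S)-4-benzyl-3-propanoyl-1,3-oxazolidin-2-one; 11 propanal
Product: 13 (4S)-4-benzyl-3-[(2S,3R)-3-hydroxy-2-methylpentanoyl]-1,3-oxazolidin-2-one, via dibutylboron Z-enolate 12 (not isolated)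
Conditions: Bu2BOTf, i-Pr2NEt, CH2Cl2, 0 °C; then 11, −78 → 0 °C; pH 7 buffer, MeOH, H2O2
Reagents that add atoms: none
Why: Evans syn aldol reaction through the Z-boron enolate and a Zimmerman–Traxler chair, in which the (S)-benzyl auxiliary sets the (2S,3R) configuration; the 3R carbinol centre is the element that later steers the Claisen step.

Step 7
Reactants: 13 (4S)-4-benzyl-3-[(2S,3R)-3-hydroxy-2-methylpentanoyl]-1,3-oxazolidin-2-one
Product: 14 (2S,3R)-3-hydroxy-2-methylpentanoic acid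
Conditions: LiOH, H2O2, THF/H2O, 0 °C; Na2SO3; HCl to pH 3
Reagents that add atoms: hydrogen peroxide, OO (its oxygen becomes the acid hydroxyl oxygen)
Why: Lithium hydroperoxide attacks the exocyclic imide carbonyl selectively, which releases the acid without retro-aldol cleavage.

Step 8
Reactants: 14 (2S,3R)-3-hydroxy-2-methylpentanoic acid; 9 (2E,4E)-2,4-dimethyl-5-(2-methyl-1,3-dioxolan-2-yl)penta-2,4-dien-1-ol
Product: 15 (2E,4E)-2,4-dimethyl-5-(2-methyl-1,3-dioxolan-2-yl)penta-2,4-dien-1-yl (2S,3R)-3-hydroxy-2-methylpentanoate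
Conditions: EDC·HCl, DMAP (cat.), CH2Cl2, 0 °C → rt
Reagents that add atoms: none
Why: Steglich esterification should acylate the primary allylic alcohol much faster than the hindered secondary hydroxyl of the acid, and epimerisation at C2 would be without consequence.

Step 9
Reactants: 15 (2E,4E)-2,4-dimethyl-5-(2-methyl-1,3-dioxolan-2-yl)penta-2,4-dien-1-yl (2S,3R)-3-hydroxy-2-methylpentanoate
Product: 17 (2R,3S,4E)-2-[(1R)-1-hydroxypropyl]-2,4-dimethyl-5-(2-methyl-1,3-dioxolan-2-yl)-3-(prop-1-en-2-yl)pent-4-enoic acid, via chelated dilithium dianion 16 (not isolated)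
Conditions: LiN(i-Pr)2 (2.3 equiv), THF, −78 → −20 °C; then 25 °C; aq NaH2PO4
Reagents that add atoms: none
Why: Dianionic Ireland–Claisen rearrangement in which the lithium alkoxide fixes the enolate geometry by chelation (carbinol arm cis to the enolate oxygen, as in Fráter–Seebach alkylations), the E-allyl unit adds through a chair on the enolate face anti to the ethyl group, and this sets the quaternary carbon (future C1) and the neighbouring CH (future C6) while it unveils the isopropenyl group.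

Step 10
Reactants: 17 (2R,3S,4E)-2-[(1R)-1-hydroxypropyl]-2,4-dimethyl-5-(2-methyl-1,3-dioxolan-2-yl)-3-(prop-1-en-2-yl)pent-4-enoic acid
Product: 18 (2S,3S,4E)-2-[(1R)-1-hydroxypropyl]-2,4-dimethyl-5-(2-methyl-1,3-dioxolan-2-yl)-3-(prop-1-en-2-yl)pent-4-en-1-ol
Conditions: LiAlH4, THF, 0 °C → reflux; aq potassium sodium tartrate
Reagents that add atoms: none
Why: Hydride reduction of the carboxylate to the primary alcohol leaves the alkenes and the ketal untouched and keeps the two oxygenated arms on the quaternary carbon different.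

Step 11
Reactants: 18 (2S,3S,4E)-2-[(1R)-1-hydroxypropyl]-2,4-dimethyl-5-(2-methyl-1,3-dioxolan-2-yl)-3-(prop-1-en-2-yl)pent-4-en-1-ol
Product: 19 (3R,4S,5S,6E)-4-{[tert-butyl(dimethyl)silyl]oxymethyl}-4,6-dimethyl-7-(2-methyl-1,3-dioxolan-2-yl)-5-(prop-1-en-2-yl)hept-6-en-3-ol
Conditions: TBSCl (1.05 equiv), imidazole, CH2Cl2, 0 °C
Reagents that add atoms: tert-butyldimethylsilyl chloride, CC(C)(C)[Si](C)(C)Cl
Why: The primary hydroxyl should be silylated selectively over the secondary hydroxyl, which is flanked by the quaternary carbon.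

Step 12
Reactants: 19 (3R,4S,5S,6E)-4-{[tert-butyl(dimethyl)silyl]oxymethyl}-4,6-dimethyl-7-(2-methyl-1,3-dioxolan-2-yl)-5-(prop-1-en-2-yl)hept-6-en-3-ol
Product: 20 (4S,5S,6E)-4-{[tert-butyl(dimethyl)silyl]oxymethyl}-4,6-dimethyl-7-(2-methyl-1,3-dioxolan-2-yl)-5-(prop-1-en-2-yl)hept-6-en-3-one
Conditions: Dess–Martin periodinane, NaHCO3, CH2Cl2, 0 °C → rt
Reagents that add atoms: none
Why: Buffered Dess–Martin oxidation removes the now spent carbinol stereocentre, and the quaternary α-carbon rules out epimerisation and β-elimination of the silyloxy group.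

Step 13
Reactants: 20 (4S,5S,6E)-4-{[tert-butyl(dimethyl)silyl]oxymethyl}-4,6-dimethyl-7-(2-methyl-1,3-dioxolan-2-yl)-5-(prop-1-en-2-yl)hept-6-en-3-one
Product: 22 (2Z,4S,5S,6E)-4-{[tert-butyl(dimethyl)silyl]oxymethyl}-4,6-dimethyl-7-(2-methyl-1,3-dioxolan-2-yl)-5-(prop-1-en-2-yl)hepta-2,6-dien-3-yl trifluoromethanesulfonate, via potassium Z-enolate 21 (not isolated)
Conditions: KN(SiMe3)2, THF, −78 °C; PhNTf2, −78 → 0 °C
Reagents that add atoms: N-phenylbis(trifluoromethanesulfonimide), O=S(=O)(N(c1ccccc1)S(=O)(=O)C(F)(F)F)C(F)(F)F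
Why: Enolisation is possible only toward the ethyl group, the bulky quaternary neighbour should enforce the Z-enolate, and O-triflation then gives the enol triflate whose vinylic hydrogen is trans to the triflate.

Step 14
Reactants: 22 (2Z,4S,5S,6E)-4-{[tert-butyl(dimethyl)silyl]oxymethyl}-4,6-dimethyl-7-(2-methyl-1,3-dioxolan-2-yl)-5-(prop-1-en-2-yl)hepta-2,6-dien-3-yl trifluoromethanesulfonate
Product: 23 tert-butyl{[(2R,3S,4E)-2,4-dimethyl-5-(2-methyl-1,3-dioxolan-2-yl)-3-(prop-1-en-2-yl)-2-(prop-1-yn-1-yl)pent-4-en-1-yl]oxy}dimethylsilane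
Conditions: LiN(i-Pr)2 (2.5 equiv), THF, −78 → 0 °C
Reagents that add atoms: none
Why: Anti-periplanar E2 elimination of triflate from the Z-enol triflate gives the methyl-capped alkyne, and no allene or regioisomer can form because the neighbouring carbon is quaternary.

Step 15
Reactants: 23 tert-butyl{[(2R,3S,4E)-2,4-dimethyl-5-(2-methyl-1,3-dioxolan-2-yl)-3-(prop-1-en-2-yl)-2-(prop-1-yn-1-yl)pent-4-en-1-yl]oxy}dimethylsilane
Product: 24 tert-butyl{[(1S,6S)-1,3,5-trimethyl-6-[(1E)-1-(2-methyl-1,3-dioxolan-2-yl)prop-1-en-2-yl]cyclohexa-2,4-dien-1-yl]methoxy}dimethylsilane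
Conditions: Ph3PAuNTf2 (2–5 mol %), CH2Cl2, 4 Å molecular sieves, 0 °C → rt
Reagents that add atoms: none
Why: Cationic monovalent gold binds the C2≡C3 alkyne of 23 and the CH2 terminus of the isopropenyl group (future C4) attacks the methyl-bearing alkyne carbon C3 anti to gold, which closes the cyclohexadiene ring in the 6-endo-dig mode and leaves gold on C2 and a tertiary cation at C5 (equivalently a cyclopropyl gold carbenoid); loss of a C4 proton and protodeauration at C2 then give the C2=C3 and C4=C5 double bonds. The closest known reaction type is the gold- or platinum-catalysed cycloisomerisation of 1,5-enynes that carry a quaternary propargylic carbon and a 1,1-disubstituted alkene to cyclohexadienes. No stereocentre is formed, and C1 (quaternary, so the 1,2-hydride shift that leads to bicyclo[3.1.0]hexenes is impossible) and C6 pass through unchanged. The step needs the isopropenyl group and not the side-chain alkene to attack, which its unhindered CH2 terminus and the tertiary cation it leads to should secure, since the side-chain CH carbon is flanked by the ketal carbon and inductively deactivated. It also needs proton loss from C4 and not from C6: the C4 hydrogens lie between the cation and the vinylgold unit and are aligned with the empty orbital, whereas the C6 alkenyl group should sit pseudoaxial (A(1,2) strain with the C5 methyl group and the quaternary C1), which places C6–H near the nodal plane. The silyl ether keeps the oxygen from adding to the activated alkyne.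

Step 16
Reactants: 24 tert-butyl{[(1S,6S)-1,3,5-trimethyl-6-[(1E)-1-(2-methyl-1,3-dioxolan-2-yl)prop-1-en-2-yl]cyclohexa-2,4-dien-1-yl]methoxy}dimethylsilane
Product: 25 {(1S,6S)-1,3,5-trimethyl-6-[(1E)-1-(2-methyl-1,3-dioxolan-2-yl)prop-1-en-2-yl]cyclohexa-2,4-dien-1-yl}methanol
Conditions: Bu4NF, THF, 0 °C → rt; water
Reagents that add atoms: none
Why: Fluoride cleaves the silyl ether under conditions that leave the ketal and the diene untouched.

Step 17
Reactants: 25 {(1S,6S)-1,3,5-trimethyl-6-[(1E)-1-(2-methyl-1,3-dioxolan-2-yl)prop-1-en-2-yl]cyclohexa-2,4-dien-1-yl}methanol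
Product: 26 (1S,6S)-1,3,5-trimethyl-6-[(1E)-1-(2-methyl-1,3-dioxolan-2-yl)prop-1-en-2-yl]cyclohexa-2,4-diene-1-carbaldehyde
Conditions: Dess–Martin periodinane, NaHCO3, CH2Cl2, 0 °C
Reagents that add atoms: none
Why: Dess–Martin oxidation gives an aldehyde on a quaternary carbon, which cannot enolise or epimerise.

Step 18
Reactants: 27 methyl 2-methyl-3-oxopentanoate; 26 (1S,6S)-1,3,5-trimethyl-6-[(1E)-1-(2-methyl-1,3-dioxolan-2-yl)prop-1-en-2-yl]cyclohexa-2,4-diene-1-carbaldehyde
Product: 29 methyl 5-hydroxy-2,4-dimethyl-3-oxo-5-{(1S,6S)-1,3,5-trimethyl-6-[(1E)-1-(2-methyl-1,3-dioxolan-2-yl)prop-1-en-2-yl]cyclohexa-2,4-dien-1-yl}pentanoate (mixture of diastereomers at C2, C4 and C5), via dilithium keto ester dianion 28 (not isolated)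
Conditions: 27 (3 equiv), LiN(i-Pr)2 (6 equiv), THF, −78 → 0 °C; then 26, −78 °C; aq NH4Cl
Reagents that add atoms: none
Why: Aldol addition of the β-keto ester dianion occurs at its more basic γ-carbon, and the three new stereocentres are removed in the next two steps.

Step 19
Reactants: 29 methyl 5-hydroxy-2,4-dimethyl-3-oxo-5-{(1S,6S)-1,3,5-trimethyl-6-[(1E)-1-(2-methyl-1,3-dioxolan-2-yl)prop-1-en-2-yl]cyclohexa-2,4-dien-1-yl}pentanoate
Product: 30 methyl 2,4-dimethyl-3,5-dioxo-5-{(1S,6S)-1,3,5-trimethyl-6-[(1E)-1-(2-methyl-1,3-dioxolan-2-yl)prop-1-en-2-yl]cyclohexa-2,4-dien-1-yl}pentanoate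
Conditions: Dess–Martin periodinane, NaHCO3, CH2Cl2, rt
Reagents that add atoms: none
Why: Dess–Martin oxidation of the δ-hydroxyl gives the β,δ-diketo ester, the open-chain form of the pyranone.

Step 20
Reactants: 30 methyl 2,4-dimethyl-3,5-dioxo-5-{(1S,6S)-1,3,5-trimethyl-6-[(1E)-1-(2-methyl-1,3-dioxolan-2-yl)prop-1-en-2-yl]cyclohexa-2,4-dien-1-yl}pentanoate
Product: 31 4-hydroxy-3,5-dimethyl-6-{(1S,6S)-1,3,5-trimethyl-6-[(1E)-1-(2-methyl-1,3-dioxolan-2-yl)prop-1-en-2-yl]cyclohexa-2,4-dien-1-yl}-2H-pyran-2-one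
Conditions: DBU, toluene, rt → 60 °C
Reagents that add atoms: none
Why: Base-promoted lactonisation (the enol oxygen of the δ-ketone attacks the ester with loss of methanol) closes the pyranone ring, and C6–H is not acidic while the side-chain ketone is masked.

Step 21
Reactants: 31 4-hydroxy-3,5-dimethyl-6-{(1S,6S)-1,3,5-trimethyl-6-[(1E)-1-(2-methyl-1,3-dioxolan-2-yl)prop-1-en-2-yl]cyclohexa-2,4-dien-1-yl}-2H-pyran-2-one
Product: 32 2-methoxy-3,5-dimethyl-6-{(1S,6S)-1,3,5-trimethyl-6-[(1E)-1-(2-methyl-1,3-dioxolan-2-yl)prop-1-en-2-yl]cyclohexa-2,4-dien-1-yl}-4H-pyran-4-one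
Conditions: MeOSO2F, CH2Cl2, rt; aq NaHCO3
Reagents that add atoms: methyl fluorosulfonate, COS(=O)(=O)F
Why: The hard methylating agent should alkylate the lactone carbonyl oxygen of the 4-hydroxy-2-pyranone, and loss of the hydroxyl proton on work-up then gives the 2-methoxy-4-pyranone.

Step 22
Reactants: 32 2-methoxy-3,5-dimethyl-6-{(1S,6S)-1,3,5-trimethyl-6-[(1E)-1-(2-methyl-1,3-dioxolan-2-yl)prop-1-en-2-yl]cyclohexa-2,4-dien-1-yl}-4H-pyran-4-one
Product: 33 2-methoxy-3,5-dimethyl-6-{(1S,6S)-1,3,5-trimethyl-6-[(2E)-4-oxopent-2-en-2-yl]cyclohexa-2,4-dien-1-yl}-4H-pyran-4-one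
Conditions: PPTS (cat.), acetone/H2O, rt
Reagents that add atoms: water, O
Why: Mild acid hydrolysis of the allylic dioxolane unmasks the enone last, so the base-sensitive doubly allylic C6–H never meets a conjugated ketone under basic conditions, and the E geometry is the thermodynamically favoured one.

**Compound list**

1 | ethyl pyruvate | CCOC(=O)C(C)=O | starting material
2 | ethyl 2-methyl-1,3-dioxolane-2-carboxylate | CCOC(=O)C1(C)OCCO1 | intermediate
3 | 2-methyl-1,3-dioxolane-2-carbaldehyde | O=CC1(C)OCCO1 | intermediate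
4 | 2-(triphenylphosphoranylidene)propanal | CC(C=O)=P(c1ccccc1)(c1ccccc1)c1ccccc1 | starting material
5 | (2E)-2-methyl-3-(2-methyl-1,3-dioxolan-2-yl)prop-2-enal | O=C/C(C)=C/C1(C)OCCO1 | intermediate
6 | triethyl 2-phosphonopropionate | CCOC(=O)C(C)P(=O)(OCC)OCC | starting material
7 | sodium salt of the carbanion of 6 | CCOC(=O)[C-](C)P(=O)(OCC)OCC.[Na+] | intermediate
8 | ethyl (2E,4E)-2,4-dimethyl-5-(2-methyl-1,3-dioxolan-2-yl)penta-2,4-dienoate | CCOC(=O)/C(C)=C/C(C)=C/C1(C)OCCO1 | intermediate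
9 | (2E,4E)-2,4-dimethyl-5-(2-methyl-1,3-dioxolan-2-yl)penta-2,4-dien-1-ol | OC/C(C)=C/C(C)=C/C1(C)OCCO1 | intermediate
10 | (4S)-4-benzyl-3-propanoyl-1,3-oxazolidin-2-one | CCC(=O)N1[C@@H](Cc2ccccc2)COC1=O | starting material
11 | propanal | CCC=O | starting material
12 | dibutylboron Z-enolate of 10 | C/C=C(\OB(CCCC)CCCC)N1[C@@H](Cc2ccccc2)COC1=O | intermediate
13 | (4S)-4-benzyl-3-[(2S,3R)-3-hydroxy-2-methylpentanoyl]-1,3-oxazolidin-2-one | CC[C@@H](O)[C@H](C)C(=O)N1[C@@H](Cc2ccccc2)COC1=O | intermediate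
14 | (2S,3R)-3-hydroxy-2-methylpentanoic acid | CC[C@@H](O)[C@H](C)C(=O)O | intermediate
15 | (2E,4E)-2,4-dimethyl-5-(2-methyl-1,3-dioxolan-2-yl)penta-2,4-dien-1-yl (2S,3R)-3-hydroxy-2-methylpentanoate | CC[C@@H](O)[C@H](C)C(=O)OC/C(C)=C/C(C)=C/C1(C)OCCO1 | intermediate
16 | chelated dilithium dianion of 15 (alkoxide and ester enolate, carbinol arm cis to the enolate oxygen) | CC[C@@H]([O-])/C(C)=C(\[O-])OC/C(C)=C/C(C)=C/C1(C)OCCO1.[Li+].[Li+] | intermediate
17 | (2R,3S,4E)-2-[(1R)-1-hydroxypropyl]-2,4-dimethyl-5-(2-methyl-1,3-dioxolan-2-yl)-3-(prop-1-en-2-yl)pent-4-enoic acid | OC(=O)[C@@]([C@@H](C(C)=C)/C(C)=C/C1(C)OCCO1)(C)[C@H](O)CC | intermediate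
18 | (2S,3S,4E)-2-[(1R)-1-hydroxypropyl]-2,4-dimethyl-5-(2-methyl-1,3-dioxolan-2-yl)-3-(prop-1-en-2-yl)pent-4-en-1-ol | OC[C@@]([C@@H](C(C)=C)/C(C)=C/C1(C)OCCO1)(C)[C@H](O)CC | intermediate
19 | (3R,4S,5S,6E)-4-{[tert-butyl(dimethyl)silyl]oxymethyl}-4,6-dimethyl-7-(2-methyl-1,3-dioxolan-2-yl)-5-(prop-1-en-2-yl)hept-6-en-3-ol | CC(C)(C)[Si](C)(C)OC[C@@]([C@@H](C(C)=C)/C(C)=C/C1(C)OCCO1)(C)[C@H](O)CC | intermediate
20 | (4S,5S,6E)-4-{[tert-butyl(dimethyl)silyl]oxymethyl}-4,6-dimethyl-7-(2-methyl-1,3-dioxolan-2-yl)-5-(prop-1-en-2-yl)hept-6-en-3-one | CC(C)(C)[Si](C)(C)OC[C@@]([C@@H](C(C)=C)/C(C)=C/C1(C)OCCO1)(C)C(=O)CC | intermediate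
21 | potassium Z-enolate of 20 | CC(C)(C)[Si](C)(C)OC[C@@]([C@@H](C(C)=C)/C(C)=C/C1(C)OCCO1)(C)/C([O-])=C/C.[K+] | intermediate
22 | (2Z,4S,5S,6E)-4-{[tert-butyl(dimethyl)silyl]oxymethyl}-4,6-dimethyl-7-(2-methyl-1,3-dioxolan-2-yl)-5-(prop-1-en-2-yl)hepta-2,6-dien-3-yl trifluoromethanesulfonate | CC(C)(C)[Si](C)(C)OC[C@@]([C@@H](C(C)=C)/C(C)=C/C1(C)OCCO1)(C)/C(OS(=O)(=O)C(F)(F)F)=C/C | intermediate
23 | tert-butyl{[(2R,3S,4E)-2,4-dimethyl-5-(2-methyl-1,3-dioxolan-2-yl)-3-(prop-1-en-2-yl)-2-(prop-1-yn-1-yl)pent-4-en-1-yl]oxy}dimethylsilane (1,5-enyne, key-step precursor) | CC(C)(C)[Si](C)(C)OC[C@@]([C@@H](C(C)=C)/C(C)=C/C1(C)OCCO1)(C)C#CC | intermediate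
24 | tert-butyl{[(1S,6S)-1,3,5-trimethyl-6-[(1E)-1-(2-methyl-1,3-dioxolan-2-yl)prop-1-en-2-yl]cyclohexa-2,4-dien-1-yl]methoxy}dimethylsilane (key-step product, silyloxymethyl cis to alkenyl) | CC(C)(C)[Si](C)(C)OC[C@@]1(C)C=C(C)C=C(C)[C@H]1/C(C)=C/C2(C)OCCO2 | intermediate
25 | {(1S,6S)-1,3,5-trimethyl-6-[(1E)-1-(2-methyl-1,3-dioxolan-2-yl)prop-1-en-2-yl]cyclohexa-2,4-dien-1-yl}methanol | OC[C@@]1(C)C=C(C)C=C(C)[C@H]1/C(C)=C/C2(C)OCCO2 | intermediate
26 | (1S,6S)-1,3,5-trimethyl-6-[(1E)-1-(2-methyl-1,3-dioxolan-2-yl)prop-1-en-2-yl]cyclohexa-2,4-diene-1-carbaldehyde | O=C[C@@]1(C)C=C(C)C=C(C)[C@H]1/C(C)=C/C2(C)OCCO2 | intermediate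
27 | methyl 2-methyl-3-oxopentanoate | CCC(=O)C(C)C(=O)OC | starting material
28 | dilithium dianion of 27 | CC=C([O-])C(C)=C([O-])OC.[Li+].[Li+] | intermediate
29 | methyl 5-hydroxy-2,4-dimethyl-3-oxo-5-{(1S,6S)-1,3,5-trimethyl-6-[(1E)-1-(2-methyl-1,3-dioxolan-2-yl)prop-1-en-2-yl]cyclohexa-2,4-dien-1-yl}pentanoate (diastereomer mixture at C2, C4, C5) | COC(=O)C(C)C(=O)C(C)C(O)[C@@]1(C)C=C(C)C=C(C)[C@H]1/C(C)=C/C2(C)OCCO2 | intermediate
30 | methyl 2,4-dimethyl-3,5-dioxo-5-{(1S,6S)-1,3,5-trimethyl-6-[(1E)-1-(2-methyl-1,3-dioxolan-2-yl)prop-1-en-2-yl]cyclohexa-2,4-dien-1-yl}pentanoate | COC(=O)C(C)C(=O)C(C)C(=O)[C@@]1(C)C=C(C)C=C(C)[C@H]1/C(C)=C/C2(C)OCCO2 | intermediate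
31 | 4-hydroxy-3,5-dimethyl-6-{(1S,6S)-1,3,5-trimethyl-6-[(1E)-1-(2-methyl-1,3-dioxolan-2-yl)prop-1-en-2-yl]cyclohexa-2,4-dien-1-yl}-2H-pyran-2-one | O=c1oc([C@@]2(C)C=C(C)C=C(C)[C@H]2/C(C)=C/C3(C)OCCO3)c(C)c(O)c1C | intermediate
32 | 2-methoxy-3,5-dimethyl-6-{(1S,6S)-1,3,5-trimethyl-6-[(1E)-1-(2-methyl-1,3-dioxolan-2-yl)prop-1-en-2-yl]cyclohexa-2,4-dien-1-yl}-4H-pyran-4-one | COc1oc([C@@]2(C)C=C(C)C=C(C)[C@H]2/C(C)=C/C3(C)OCCO3)c(C)c(=O)c1C | intermediate
33 | 2-methoxy-3,5-dimethyl-6-{(1S,6S)-1,3,5-trimethyl-6-[(2E)-4-oxopent-2-en-2-yl]cyclohexa-2,4-dien-1-yl}-4H-pyran-4-one (CNP0353320.2) | COc1oc([C@@]2(C)C=C(C)C=C(C)[C@H]2/C(C)=C/C(C)=O)c(C)c(=O)c1C | target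

**Step count**

Total step count: 22.
Longest linear sequence: 20 steps (steps 1–5 and 8–22); steps 6 and 7 form the side branch to acid 14.

**Steps most likely to fail**

Step 15. After ring closure the C5 cation may lose the C6 proton instead of a C4 proton, which would give the diene conjugated with the side chain and erase the C6 stereocentre. The cation may also be captured by the silyl ether oxygen, or the cyclopropyl gold carbenoid may rearrange. The fallback separates ring closure from alkene formation. It sets out from 23: the same gold catalyst in wet dioxane should let water trap the C5 cation (hydroxycyclisation of the 1,5-enyne) and give tert-butyl{[(1S,6S)-5-hydroxy-1,3,5-trimethyl-6-[(1E)-1-(2-methyl-1,3-dioxolan-2-yl)prop-1-en-2-yl]cyclohex-2-en-1-yl]methoxy}dimethylsilane F1 as a mixture of C5 epimers. Syn-dehydration with the Burgess reagent in warm toluene should then remove the more acidic allylic C4 hydrogen and come back to the route at 24.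

Step 9. The dilithium dianion may fragment (loss of the dienyl alkoxide through a ketene) faster than the hindered tetrasubstituted enolate rearranges. The allyl unit may also add to both enolate faces or through a boat. Any such error gives diastereomers, because the carbinol centre is still present, and these can be separated at 17 or 18. The fallback replaces chelate control by a stable silyl ketene acetal whose geometry is set by a chiral base. It sets out from 15: silylation with Et3SiCl and imidazole should give (2E,4E)-2,4-dimethyl-5-(2-methyl-1,3-dioxolan-2-yl)penta-2,4-dien-1-yl (2S,3R)-2-methyl-3-(triethylsilyloxy)pentanoate F2. Enolisation of this α-branched (2S) ester with LiN[CH(CH3)Ph]2 and Me3SiCl present from the start uses the enantiomer of the amide that places the silyloxy-bearing arm cis to the enolate oxygen. Ireland–Claisen rearrangement of the silyl ketene acetal at 25–60 °C and mild aqueous work-up should then give (2R,3S,4E)-2,4-dimethyl-5-(2-methyl-1,3-dioxolan-2-yl)-3-(prop-1-en-2-yl)-2-[(1R)-1-(triethylsilyloxy)propyl]pent-4-enoic acid F3. Bu4NF removes the triethylsilyl group and the fallback comes back to the route at 17.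

Step 21. Methylation may occur at the C4 hydroxyl oxygen and give the 4-methoxy-2-pyranone isomer, or the acid set free may open the dioxolane too early. The fallback avoids the hydroxypyranone altogether. It sets out from 30: cyclodehydration of the β,δ-diketo ester with PPh3 and CCl4 in THF keeps the ester methoxy group as the C2 methoxy group and comes back to the route at 32, skipping 31, without any new compound.

**Further compounds**

F1 | step 15 | tert-butyl{[(1S,6S)-5-hydroxy-1,3,5-trimethyl-6-[(1E)-1-(2-methyl-1,3-dioxolan-2-yl)prop-1-en-2-yl]cyclohex-2-en-1-yl]methoxy}dimethylsilane (C5 epimers) | CC(C)(C)[Si](C)(C)OC[C@@]1(C)C=C(C)CC(C)(O)[C@H]1/C(C)=C/C2(C)OCCO2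
F2 | step 9 | (2E,4E)-2,4-dimethyl-5-(2-methyl-1,3-dioxolan-2-yl)penta-2,4-dien-1-yl (2S,3R)-2-methyl-3-(triethylsilyloxy)pentanoate | CC[C@@H](O[Si](CC)(CC)CC)[C@H](C)C(=O)OC/C(C)=C/C(C)=C/C1(C)OCCO1
F3 | step 9 | (2R,3S,4E)-2,4-dimethyl-5-(2-methyl-1,3-dioxolan-2-yl)-3-(prop-1-en-2-yl)-2-[(1R)-1-(triethylsilyloxy)propyl]pent-4-enoic acid | OC(=O)[C@@]([C@@H](C(C)=C)/C(C)=C/C1(C)OCCO1)(C)[C@H](O[Si](CC)(CC)CC)CC
F0 | step 21 | none | none
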